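**Numbering.** Ring A building block 1 → 2 → 3; ring B building block 4 → 5 → 6 → 7; coupled series 8 → 9 → 10 → 11 → 12 → 13 → 14 → 15 (target). Names and SMILES are in the compound list after the steps.

## Analysis of the target

The target 15 is a flavone, a 4H-chromen-4-one in which benzo ring A is fused to pyranone ring C and an aryl group, ring B, sits on C2. Ring A has no hydrogen left: C5 and C6 carry free hydroxyls, C7 and C8 carry methoxy groups, C8a carries the ring oxygen O1 and C4a carries the carbonyl carbon C4, so five oxygens sit on ring A. Ring B is a 2-hydroxy-6-methoxyphenyl group, and the molecule has no stereocenter or other element of chirality, so the problem is purely one of regiochemistry among six aryl oxygens. The sensitive parts are the 5,6-dihydroxy unit on a very electron-rich ring (oxidised to a quinone by air in base), the O1–C2 bond of ring C (opened by acid or base, after which any free ortho-phenol, including one on ring B, can reclose), and the methyl ethers, which must stay. The difficulty is to leave exactly O5 and O6 free while O7 and O8 remain methylated, and to tell O2' from O6'. The strategy rests on C4a being flanked by two oxygen-bearing carbons, C5 and C8a: if ring C is closed through the other of these two oxygens, the same atoms make up a 5,8-dihydroxy-6,7-dimethoxy ring A. That ring is a para-hydroquinone with two adjacent methoxy groups, locally symmetric, and it can be made from a 5,6,7,8-tetramethoxy ring without having to distinguish the four ethers.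

## Retrosynthetic reasoning

**15 from 14.** The O2'–H bond is traced back to an O2'–allyl bond. The 2'-oxygen has to be blocked whenever ring C is open, and the block has to survive base, hot protic acid and a one-electron oxidant. An allyl ether does, and zerovalent palladium removes it at the end under neutral conditions that touch neither the methyl ethers nor the oxidisable dihydroxy unit.

**14 from 12 through 13.** This is the key disconnection. The O1–C2 bond of 14 is cut to give the ring-opened diketone 13, and 13 is reclosed on paper through its other ortho-hydroxyl, which gives the isomeric flavone 12. The cut is made here because it converts the awkward 5,6-dihydroxy-7,8-dimethoxy pattern into the para-hydroquinone pattern of 12, which is accessible without selective ether cleavage. The forward reaction has to open ring C of 12, turn the acyl group, close onto the former C5 oxygen and settle on 14 under thermodynamic control, with ring B kept out of the reclosure.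

**12 from 11 from 10.** The hydroxyls at C5 and C8 of 12 are traced to the two carbonyls of quinone 11, and these to the methoxy groups at C5 and C8 of the tetramethyl ether 10. Oxidative demethylation picks the para pair by itself, so nothing in ring A has to be differentiated. This also fixes the oxygen count: ring A of 12 carries five oxygens (O1, O5, O6, O7, O8). A ketone building block with only four ring oxygens would leave a hydrogen at C5, so the aryl ketone must be pentaoxygenated, and 3 is the simplest such compound in which only the future O1 is free.

**10 from 9 from 8, and 8 from 3 and 7.** The O1–C2 bond of 10 is cut to diketone 9 (cyclodehydration in the forward sense). The C2–C3 bond of 9 is cut to the aryl ester 8 (Baker–Venkataraman acyl transfer), and the ester C–O bond to phenol 3 and acid chloride 7. Since 3 has a single free hydroxyl and ring B has none, ring C of 10 can close in one way only.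

**3 from 2 from 1.** The C–OMe bond at the future C8 is cut to a C–Br bond and then to C–H. The catalogue ketone 1 has exactly one ring hydrogen, next to its hydroxyl, so both steps are regiochemically fixed.

**7 from 6 from 5 from 4.** The acid chloride 7 comes from acid 6, and 6 from the catalogue acid 4 by allylation of both acidic oxygens to 5 and hydrolysis of the ester only.

## Alternatives that were turned down

Alternative 1: Ring A is built from a four-membered ring, the bond that becomes C8a–C4a being formed last. The forward key step is thermolysis of 4-(1-ethoxyethenyl)-4-hydroxy-2,3-dimethoxycyclobut-2-en-1-one A2, a cyclobutenone obtained by adding a lithiated enol ether to a squaric diester. Four-electron ring opening of A2 gives a dienylketene, and six-electron electrocyclisation and tautomerisation then give the hydroquinone 2-ethoxy-5,6-dimethoxybenzene-1,4-diol A1.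
- For: the five oxygens of ring A are different by construction (two methoxy, two hydroxy, one ethoxy). After C-acylation of A1 at its one free carbon, ring C can close only through the hydroxyl next to a methoxy group, and the ethoxy group ends up peri to the carbonyl, where it alone is cleaved easily. No equilibrium is involved.
- Against: A2 has to be prepared by cryogenic organolithium chemistry. A1 is an air-sensitive hydroquinone that still has to be C-acylated between two oxygens, aroylated on two hydroxyls, rearranged, cyclised and de-ethylated. The sequence is clearly longer.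
- Comparison: on certainty of the ring A pattern this alternative is stronger. The chosen route offers a shorter path from a catalogue ketone by standard flavone chemistry, and it places its single unproven event late, where an independent fallback from the same intermediate 10 exists.

Alternative 2: O1–C8a and C4–C4a are cut together, so ring A enters as an aryne. Fluoride releases a symmetric aryne from 2,3,4,5-tetramethoxy-6-(trimethylsilyl)phenyl trifluoromethanesulfonate A5. The carboxylate of 3-[2-(benzyloxy)-6-methoxyphenyl]prop-2-ynoic acid A4 adds to it, and the aryl anion takes over the acyl group. The resulting ortho-hydroxyaryl ynone closes 6-endo-dig to 2-[2-(benzyloxy)-6-methoxyphenyl]-5,6,7,8-tetramethoxy-4H-chromen-4-one A3.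
- For: the aryne from A5 is symmetric, so the insertion has no regiochemistry, and the whole flavone core of A3 forms in one convergent step.
- Against: A5 is a hexasubstituted benzene that itself needs several steps, and A4 is prone to decarboxylation. A3 carries ring A as the tetramethyl ether, so O5 and O6 still have to be freed selectively afterwards.
- Comparison: the endgame from A3 would be chelation-guided demethylation, the same chemistry as the fallback of the chosen route, and it is at least as predictable as an equilibrium. The chosen route reaches the same kind of tetramethoxyflavone (10) by plain acylation chemistry from stock materials and then has two independent ways to differentiate ring A.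

Alternative 3: Ring B is built onto a finished chromone by forming C1'–C2', C2'–C3' and C5'–C6'. Cyclobut-2-en-1-one A8 opens thermally to a vinylketene, which adds across the ynol ether 5,6,7,8-tetramethoxy-2-(methoxyethynyl)-4H-chromen-4-one A7. The vinylcyclobutenone so formed opens and recloses to the phenol 2-(2-hydroxy-6-methoxyphenyl)-5,6,7,8-tetramethoxy-4H-chromen-4-one A6.
- For: the mechanism puts hydroxyl and methoxy on either side of the chromone-bearing carbon, so ring B of A6 arrives with O2' free and O6' methylated and needs no protecting group. On this point it is stronger than the chosen route.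
- Against: A7 is a push–pull alkyne, conjugated to the chromone enone and therefore a poor partner for a ketene. A8 is volatile and polymerises easily. Ring A of A6 again arrives fully methylated, so the real problem of the target is left open.
- Comparison: the chosen route spends two routine steps on ring B from the commercial acid 4 and puts its effort into ring A, which is where the target is difficult.

Key step: step 9

Assumption: the acid-mediated equilibrium between 12 and 14 is taken to lie on the side of 14, as it does for the unmethylated 5,8-/5,6-dihydroxyflavone pair.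

## Route

Step 1
Reactants: 1 1-(6-hydroxy-2,3,4-trimethoxyphenyl)ethan-1-one
Product: 2 1-(3-bromo-2-hydroxy-4,5,6-trimethoxyphenyl)ethan-1-one
Conditions: NBS (1.05 equiv), MeCN, 0 °C to rt
Reagents that add atoms: N-bromosuccinimide, O=C1CCC(=O)N1Br
Why: Electrophilic aromatic bromination; the only ring hydrogen is ortho to the hydroxyl and para to a methoxy group, so substitution there should be fast and unambiguous, and the ketone methyl does not compete under non-radical conditions.

Step 2
Reactants: 2 1-(3-bromo-2-hydroxy-4,5,6-trimethoxyphenyl)ethan-1-one
Product: 3 1-(2-hydroxy-3,4,5,6-tetramethoxyphenyl)ethan-1-one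
Conditions: NaOMe (excess, in MeOH), CuBr (0.3 equiv), DMF, 110 °C, N2; then dilute HCl
Reagents that add atoms: sodium methoxide, [Na+].[O-]C
Why: CuBr-mediated Ullmann-type methoxylation of an aryl bromide, of the kind used to turn ortho-bromophenols bearing a carbonyl group into the methoxy compounds; the phenoxide formed in the medium shields the ketone from methoxide.

Step 3
Reactants: 4 2-hydroxy-6-methoxybenzoic acid
Product: 5 prop-2-enyl 2-methoxy-6-(prop-2-enyloxy)benzoate
Conditions: allyl bromide (2.5 equiv), K2CO3, DMF, 60 °C
Reagents that add atoms: allyl bromide (3-bromoprop-1-ene), C=CCBr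
Why: Williamson-type O-alkylation of both the phenoxide and the carboxylate; exhaustive allylation avoids any selectivity question.

Step 4
Reactants: 5 prop-2-enyl 2-methoxy-6-(prop-2-enyloxy)benzoate
Product: 6 2-methoxy-6-(prop-2-enyloxy)benzoic acid
Conditions: KOH, EtOH/H2O, reflux; then HCl
Reagents that add atoms: potassium hydroxide, [K+].[OH-]
Why: Saponification; the aryl allyl ether is inert to hydroxide, and the doubly ortho-substituted ester needs heat but offers no other electrophilic site.

Step 5
Reactants: 6 2-methoxy-6-(prop-2-enyloxy)benzoic acid; 3 1-(2-hydroxy-3,4,5,6-tetramethoxyphenyl)ethan-1-one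
Product: 8 2-acetyl-3,4,5,6-tetramethoxyphenyl 2-methoxy-6-(prop-2-enyloxy)benzoate, via acid chloride 7 (not isolated)
Conditions: (COCl)2, DMF (cat.), CH2Cl2, 0 °C to rt, evaporate; then 3, pyridine, DMAP (cat.), 60 °C
Reagents that add atoms: oxalyl chloride, ClC(=O)C(=O)Cl (supplies the chlorine of 7; none of its atoms remain in 8)
Why: Acid chloride formation followed by DMAP-catalysed O-acylation of the single free phenol of 3; both partners are hindered, hence the nucleophilic catalyst and warming.

Step 6
Reactants: 8 2-acetyl-3,4,5,6-tetramethoxyphenyl 2-methoxy-6-(prop-2-enyloxy)benzoate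
Product: 9 1-(2-hydroxy-3,4,5,6-tetramethoxyphenyl)-3-[2-methoxy-6-(prop-2-enyloxy)phenyl]propane-1,3-dione
Conditions: KOtBu (3 equiv), THF, 0 °C to rt; then dilute HCl
Reagents that add atoms: none
Why: Baker–Venkataraman rearrangement: the ketone enolate attacks the neighbouring aryl ester through a six-membered transition state and the phenoxide leaves, forming the C2–C3 bond of the later flavone; anhydrous base avoids ester hydrolysis.

Step 7
Reactants: 9 1-(2-hydroxy-3,4,5,6-tetramethoxyphenyl)-3-[2-methoxy-6-(prop-2-enyloxy)phenyl]propane-1,3-dione
Product: 10 5,6,7,8-tetramethoxy-2-[2-methoxy-6-(prop-2-enyloxy)phenyl]-4H-chromen-4-one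
Conditions: H2SO4 (cat.), AcOH, 80 °C
Reagents that add atoms: none
Why: Acid-catalysed cyclodehydration of an ortho-hydroxyaryl 1,3-diketone to the flavone; the only free phenol is the one that becomes O1, so a single closure is possible, and the time is kept short to spare the C5 methyl ether.

Step 8
Reactants: 10 5,6,7,8-tetramethoxy-2-[2-methoxy-6-(prop-2-enyloxy)phenyl]-4H-chromen-4-one
Product: 12 5,8-dihydroxy-6,7-dimethoxy-2-[2-methoxy-6-(prop-2-enyloxy)phenyl]-4H-chromen-4-one, via flavone-5,8-quinone 11 (not isolated)
Conditions: (NH4)2Ce(NO3)6 (2.5 equiv), MeCN/H2O, 0 °C; extract into EtOAc, then aq. Na2S2O4, rt, Ar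
Reagents that add atoms: water, O (the oxygens on C5 and C8 of 11 and 12 come from water, the methoxy oxygens leave as methanol)
Why: Oxidative demethylation of a para-dialkoxyarene to the para-quinone by (NH4)2Ce(NO3)6, a tetravalent cerium salt, as in the preparation of 2,3-dimethoxy-1,4-benzoquinones from 1,2,3,4-tetramethoxyarenes, followed by Na2S2O4 reduction of the quinone to the hydroquinone. Ring A with five oxygens is the more easily oxidised ring, and ring B has no para pair of oxygens from which a quinone could form.

Step 9
Reactants: 12 5,8-dihydroxy-6,7-dimethoxy-2-[2-methoxy-6-(prop-2-enyloxy)phenyl]-4H-chromen-4-one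
Product: 14 5,6-dihydroxy-7,8-dimethoxy-2-[2-methoxy-6-(prop-2-enyloxy)phenyl]-4H-chromen-4-one, via ring-opened 1,3-diketone 13 (not isolated)
Conditions: conc. HCl/AcOH (1:4), degassed, 100 °C, Ar
Reagents that add atoms: water, O (adds at C2 to give 13 and is lost again on reclosure; none of its atoms remain in 14)
Why: Protonation of the C4 carbonyl turns ring C into a hydroxypyrylium-type cation, water adds at C2 and the O1–C2 bond breaks, giving diketone 13, in which the two carbons flanking the acyl-bearing carbon of ring A both carry free hydroxyls. Rotation about the aryl–C4 bond brings the former C5 hydroxyl to the ring B-side carbonyl, to which it adds in a 6-exo-trig closure, and loss of water forms the new O1–C2 bond and ring C of 14. This is the Wessely–Moser rearrangement, the closest case being the conversion of 5,8-dihydroxyflavone into 5,6-dihydroxyflavone. No stereocenter is formed. The step needs thermodynamic selection between the two closures of 13: 14 should be favoured because its C6 hydroxyl donates a hydrogen bond to O5, which in turn chelates the C4 carbonyl, and because the methoxy group that was wedged between O5 and O7 in 12 now sits next to the unsubstituted ring oxygen. Closure through ring B is excluded because O2' is an allyl ether and O6' a methyl ether. Hydrochloric acid is chosen over HBr or HI because chloride readily cleaves only a methoxy group peri to the carbonyl, which neither 12 nor 14 has, and air is excluded because 12 is a hydroquinone.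

Step 10
Reactants: 14 5,6-dihydroxy-7,8-dimethoxy-2-[2-methoxy-6-(prop-2-enyloxy)phenyl]-4H-chromen-4-one
Product: 15 5,6-dihydroxy-2-(2-hydroxy-6-methoxyphenyl)-7,8-dimethoxy-4H-chromen-4-one
Conditions: Pd(PPh3)4 (5 mol %), morpholine, THF, rt, Ar
Reagents that add atoms: none
Why: Tsuji–Trost-type deallylation: zerovalent palladium ionises the aryl allyl ether to a π-allyl complex and the phenoxide, and morpholine traps the allyl group; the conditions are neutral and non-oxidising and leave the methyl ethers alone.

## Compound list

1 | 1-(6-hydroxy-2,3,4-trimethoxyphenyl)ethan-1-one | CC(=O)c1c(O)cc(OC)c(OC)c1OC | starting material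
2 | 1-(3-bromo-2-hydroxy-4,5,6-trimethoxyphenyl)ethan-1-one | CC(=O)c1c(O)c(Br)c(OC)c(OC)c1OC | intermediate
3 | 1-(2-hydroxy-3,4,5,6-tetramethoxyphenyl)ethan-1-one | CC(=O)c1c(O)c(OC)c(OC)c(OC)c1OC | intermediate
4 | 2-hydroxy-6-methoxybenzoic acid | COc1cccc(O)c1C(=O)O | starting material
5 | prop-2-enyl 2-methoxy-6-(prop-2-enyloxy)benzoate | C=CCOC(=O)c1c(OC)cccc1OCC=C | intermediate
6 | 2-methoxy-6-(prop-2-enyloxy)benzoic acid | C=CCOc1cccc(OC)c1C(=O)O | intermediate
7 | 2-methoxy-6-(prop-2-enyloxy)benzoyl chloride | C=CCOc1cccc(OC)c1C(Cl)=O | intermediate
8 | 2-acetyl-3,4,5,6-tetramethoxyphenyl 2-methoxy-6-(prop-2-enyloxy)benzoate | CC(=O)c1c(OC(=O)c2c(OC)cccc2OCC=C)c(OC)c(OC)c(OC)c1OC | intermediate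
9 | 1-(2-hydroxy-3,4,5,6-tetramethoxyphenyl)-3-[2-methoxy-6-(prop-2-enyloxy)phenyl]propane-1,3-dione | C=CCOc1cccc(OC)c1C(=O)CC(=O)c1c(O)c(OC)c(OC)c(OC)c1OC | intermediate
10 | 5,6,7,8-tetramethoxy-2-[2-methoxy-6-(prop-2-enyloxy)phenyl]-4H-chromen-4-one | C=CCOc1cccc(OC)c1-c1cc(=O)c2c(OC)c(OC)c(OC)c(OC)c2o1 | intermediate
11 | 6,7-dimethoxy-2-[2-methoxy-6-(prop-2-enyloxy)phenyl]-4H-chromene-4,5,8-trione | C=CCOc1cccc(OC)c1C1=CC(=O)C2=C(O1)C(=O)C(OC)=C(OC)C2=O | intermediate
12 | 5,8-dihydroxy-6,7-dimethoxy-2-[2-methoxy-6-(prop-2-enyloxy)phenyl]-4H-chromen-4-one | C=CCOc1cccc(OC)c1-c1cc(=O)c2c(O)c(OC)c(OC)c(O)c2o1 | intermediate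
13 | 1-[2-methoxy-6-(prop-2-enyloxy)phenyl]-3-(2,3,6-trihydroxy-4,5-dimethoxyphenyl)propane-1,3-dione | C=CCOc1cccc(OC)c1C(=O)CC(=O)c1c(O)c(O)c(OC)c(OC)c1O | intermediate
14 | 5,6-dihydroxy-7,8-dimethoxy-2-[2-methoxy-6-(prop-2-enyloxy)phenyl]-4H-chromen-4-one | C=CCOc1cccc(OC)c1-c1cc(=O)c2c(O)c(O)c(OC)c(OC)c2o1 | intermediate
15 | 5,6-dihydroxy-2-(2-hydroxy-6-methoxyphenyl)-7,8-dimethoxy-4H-chromen-4-one | COc1cccc(O)c1-c1cc(=O)c2c(O)c(O)c(OC)c(OC)c2o1 | target

## Step count and weak points

Total: 10 steps. Longest linear sequence: 8 steps (steps 1, 2, 5, 6, 7, 8, 9, 10; the ring B branch through steps 3 and 4 is equally long).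

**Step 9 (key step).** Three things can fail. The equilibration may not end on the side of 14, or may stop at a mixture, because the preference for the 5,6-dihydroxy isomer is not established for this methoxy pattern. Ring opening may be slow, since the chelated C5 hydroxyl lowers the reactivity of the carbonyl and C2 is shielded by a doubly ortho-substituted aryl group; harsher conditions would then bring acid cleavage of the allyl ether, after which ring B could take part in the reclosure. Adventitious air would oxidise the hydroquinone. The fallback replaces equilibration by chelation-controlled ether cleavage and sets out from 10. Deallylation with Pd(PPh3)4 and morpholine should give 2-(2-hydroxy-6-methoxyphenyl)-5,6,7,8-tetramethoxy-4H-chromen-4-one F1, the same compound as A6. Anhydrous AlBr3 in MeCN (0 °C to rt) should then cleave first the C5 methyl ether, which is peri to the carbonyl, and next the C6 methyl ether, which is activated by the aluminium chelate spanning O4 and O5. The ethers at C7, C8 and C6' have no such activation. This returns to the route at the target 15.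

**Step 8.** The one-electron oxidant may attack ring B or the allyl group instead of ring A, or ring A, which is deactivated by the pyranone carbonyl, may react sluggishly and suffer over-oxidation on forcing. The fallback goes through a para-methoxyphenol, which is oxidised far more easily, and sets out from 10. Aqueous HCl in EtOH at reflux should remove only the C5 methyl group and give 5-hydroxy-6,7,8-trimethoxy-2-[2-methoxy-6-(prop-2-enyloxy)phenyl]-4H-chromen-4-one F2. PhI(OAc)2 in MeCN/H2O at 0 °C should then convert the 5-hydroxy-8-methoxy pair into the quinone. This returns to the route at 11, which is reduced as in step 8.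

**Step 2.** Reduction of the C–Br bond back to C–H can compete with C–O coupling, and hot methoxide may cause condensation at the methyl ketone. The fallback does without the fourth methoxy group and introduces O8 by para-hydroxylation instead. It sets out from 1 and uses acid chloride 7. O-acylation as in step 5 should give 2-acetyl-3,4,5-trimethoxyphenyl 2-methoxy-6-(prop-2-enyloxy)benzoate F3. KOtBu in THF should rearrange it to 1-(6-hydroxy-2,3,4-trimethoxyphenyl)-3-[2-methoxy-6-(prop-2-enyloxy)phenyl]propane-1,3-dione F4, and H2SO4 in AcOH should close this to 5,6,7-trimethoxy-2-[2-methoxy-6-(prop-2-enyloxy)phenyl]-4H-chromen-4-one F5. Aqueous HCl in EtOH at reflux should remove the peri methyl group and give 5-hydroxy-6,7-dimethoxy-2-[2-methoxy-6-(prop-2-enyloxy)phenyl]-4H-chromen-4-one F6. Elbs oxidation with K2S2O8 in aqueous KOH/pyridine should then give potassium 5-hydroxy-6,7-dimethoxy-2-[2-methoxy-6-(prop-2-enyloxy)phenyl]-4-oxo-4H-chromen-8-yl sulfate F7, which warm dilute HCl hydrolyses. This returns to the route at 12. Its weak point is the modest efficiency that is usual for persulfate hydroxylations.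

**Step 6.** The enolate has to attack an ester carbonyl flanked by two ortho alkoxy groups, so acyl transfer may be slow and cleavage of the ester back to 3 may compete. The fallback forms the C2–C3 bond intermolecularly and sets out from 3 and 7. Compound 3 is converted into its dianion with LiN(SiMe3)2 (3 equiv, THF, −78 °C) and C-acylated directly with 7. This returns to the route at 9; no new compound arises, which is entry F0.

## Further compounds

F1 | step 9 | 2-(2-hydroxy-6-methoxyphenyl)-5,6,7,8-tetramethoxy-4H-chromen-4-one | COc1cccc(O)c1-c1cc(=O)c2c(OC)c(OC)c(OC)c(OC)c2o1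
F2 | step 8 | 5-hydroxy-6,7,8-trimethoxy-2-[2-methoxy-6-(prop-2-enyloxy)phenyl]-4H-chromen-4-one | C=CCOc1cccc(OC)c1-c1cc(=O)c2c(O)c(OC)c(OC)c(OC)c2o1
F3 | step 2 | 2-acetyl-3,4,5-trimethoxyphenyl 2-methoxy-6-(prop-2-enyloxy)benzoate | CC(=O)c1c(OC(=O)c2c(OC)cccc2OCC=C)cc(OC)c(OC)c1OC
F4 | step 2 | 1-(6-hydroxy-2,3,4-trimethoxyphenyl)-3-[2-methoxy-6-(prop-2-enyloxy)phenyl]propane-1,3-dione | C=CCOc1cccc(OC)c1C(=O)CC(=O)c1c(O)cc(OC)c(OC)c1OC
F5 | step 2 | 5,6,7-trimethoxy-2-[2-methoxy-6-(prop-2-enyloxy)phenyl]-4H-chromen-4-one | C=CCOc1cccc(OC)c1-c1cc(=O)c2c(OC)c(OC)c(OC)cc2o1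
F6 | step 2 | 5-hydroxy-6,7-dimethoxy-2-[2-methoxy-6-(prop-2-enyloxy)phenyl]-4H-chromen-4-one | C=CCOc1cccc(OC)c1-c1cc(=O)c2c(O)c(OC)c(OC)cc2o1
F7 | step 2 | potassium 5-hydroxy-6,7-dimethoxy-2-[2-methoxy-6-(prop-2-enyloxy)phenyl]-4-oxo-4H-chromen-8-yl sulfate | C=CCOc1cccc(OC)c1-c1cc(=O)c2c(O)c(OC)c(OC)c(OS(=O)(=O)[O-])c2o1.[K+]
F0 | step 6 | none | none
A1 | alternative 1 | 2-ethoxy-5,6-dimethoxybenzene-1,4-diol | CCOc1cc(O)c(OC)c(OC)c1O
A2 | alternative 1 | 4-(1-ethoxyethenyl)-4-hydroxy-2,3-dimethoxycyclobut-2-en-1-one | C=C(OCC)C1(O)C(OC)=C(OC)C1=O
A3 | alternative 2 | 2-[2-(benzyloxy)-6-methoxyphenyl]-5,6,7,8-tetramethoxy-4H-chromen-4-one | COc1cccc(OCc2ccccc2)c1-c1cc(=O)c2c(OC)c(OC)c(OC)c(OC)c2o1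
A4 | alternative 2 | 3-[2-(benzyloxy)-6-methoxyphenyl]prop-2-ynoic acid | COc1cccc(OCc2ccccc2)c1C#CC(=O)O
A5 | alternative 2 | 2,3,4,5-tetramethoxy-6-(trimethylsilyl)phenyl trifluoromethanesulfonate | COc1c(OC)c(OC)c(OS(=O)(=O)C(F)(F)F)c([Si](C)(C)C)c1OC
A6 | alternative 3 | 2-(2-hydroxy-6-methoxyphenyl)-5,6,7,8-tetramethoxy-4H-chromen-4-one | COc1cccc(O)c1-c1cc(=O)c2c(OC)c(OC)c(OC)c(OC)c2o1
A7 | alternative 3 | 5,6,7,8-tetramethoxy-2-(methoxyethynyl)-4H-chromen-4-one | COC#Cc1cc(=O)c2c(OC)c(OC)c(OC)c(OC)c2o1
A8 | alternative 3 | cyclobut-2-en-1-one | O=C1C=CC1
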